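**Assumption:** the target has no stereocentre and is achiral, so there is no enantiomer to select; the only stereo-element on the way is the (E)-alkene of the chalcone, which is consumed later.

**Retrosynthetic overview**
- Target ⇐ tetra-O-benzyl isoflavone by neutral hydrogenolysis, which keeps the tertiary alcohol (flanked by two phenols) away from acid.
- Pyranone ring (the only ring built, formed last) ⇐ acid ring closure of a 1,2-diaryl-3,3-dimethoxypropan-1-one, obtained by oxidative 1,2-aryl shift of a 2'-hydroxychalcone.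
- Chalcone ⇐ intermolecular Claisen–Schmidt aldol condensation of 2-hydroxy-4,6-bis(benzyloxy)acetophenone (A ring) with the fully substituted B-ring benzaldehyde; this is the key C–C bond and becomes C2–C3 of the isoflavone.
- B-ring aldehyde ⇐ bromination, then Br/Li exchange and DMF; side chain ⇐ hydration of a prenyl group installed by Br/Li exchange on 1,3-bis(benzyloxy)-2-bromo-4-methoxybenzene.
- That bromide ⇐ isovanillin (bromination, benzylation, Baeyer–Villiger, benzylation); A-ring ketone ⇐ phloroacetophenone.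

**Route**

Step 1
Reactants: 1 isovanillin (3-hydroxy-4-methoxybenzaldehyde)
Product: 2 2-bromo-3-hydroxy-4-methoxybenzaldehyde
Conditions: Br2 (1.05 eq), NaOAc, Fe powder (cat.), AcOH, rt
Reagents that add atoms: bromine, BrBr
Why: Electrophilic aromatic bromination directed ortho to the free phenol gives the 2-bromo isomer, the established regiochemical outcome for isovanillin.

Step 2
Reactants: 2 2-bromo-3-hydroxy-4-methoxybenzaldehyde
Product: 3 3-(benzyloxy)-2-bromo-4-methoxybenzaldehyde
Conditions: BnBr, K2CO3, DMF, rt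
Reagents that add atoms: benzyl bromide, BrCc1ccccc1
Why: Williamson ether synthesis on an acidic phenol; no competing nucleophile is present.

Step 3
Reactants: 3 3-(benzyloxy)-2-bromo-4-methoxybenzaldehyde
Product: 5 3-(benzyloxy)-2-bromo-4-methoxyphenol, via aryl formate 4 (not isolated)
Conditions: mCPBA, CH2Cl2, rt; then K2CO3 (cat.), MeOH, rt
Reagents that add atoms: mCPBA, OOC(=O)c1cccc(Cl)c1
Why: Baeyer–Villiger oxidation in which the electron-rich aryl group (p-OMe) migrates to oxygen, followed by methanolysis of the formate, turns CHO into OH.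

Step 4
Reactants: 5 3-(benzyloxy)-2-bromo-4-methoxyphenol
Product: 6 1,3-bis(benzyloxy)-2-bromo-4-methoxybenzene
Conditions: BnBr, K2CO3, DMF, 50 °C
Reagents that add atoms: benzyl bromide, BrCc1ccccc1
Why: Williamson ether synthesis; it leaves the bromine exactly between the two benzyloxy groups, where the side chain has to go.

Step 5
Reactants: 6 1,3-bis(benzyloxy)-2-bromo-4-methoxybenzene; 7 prenyl bromide (1-bromo-3-methylbut-2-ene)
Product: 10 1,3-bis(benzyloxy)-4-methoxy-2-(3-methylbut-2-en-1-yl)benzene, via aryllithium 8 (not isolated), via arylcopper 9 (not isolated)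
Conditions: n-BuLi (1.05 eq), THF, −78 °C; CuBr·SMe2 (1.05 eq), −78 → −40 °C; then 7, −78 °C → rt
Reagents that add atoms: none
Why: Br/Li exchange at −78 °C outruns benzylic deprotonation, and the arylcopper allylates prenyl bromide at its unhindered primary carbon (SN2-type copper-mediated allylation).

Step 6
Reactants: 10 1,3-bis(benzyloxy)-4-methoxy-2-(3-methylbut-2-en-1-yl)benzene
Product: 12 4-[2,6-bis(benzyloxy)-3-methoxyphenyl]-2-methylbutan-2-ol, via organomercurial 11 (not isolated)
Conditions: Hg(OAc)2, THF/H2O (1:1), rt; then 3 M NaOH, NaBH4, 0 °C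
Reagents that add atoms: water, O
Why: Oxymercuration–demercuration gives Markovnikov hydration of the trisubstituted alkene to the tertiary alcohol without rearrangement, and both phenols are capped so no chroman can form.

Step 7
Reactants: 12 4-[2,6-bis(benzyloxy)-3-methoxyphenyl]-2-methylbutan-2-ol
Product: 13 4-[2,6-bis(benzyloxy)-3-bromo-5-methoxyphenyl]-2-methylbutan-2-ol
Conditions: NBS (1.05 eq), MeCN, 0 °C, dark
Reagents that add atoms: N-bromosuccinimide, O=C1CCC(=O)N1Br
Why: Electrophilic aromatic bromination goes to the ring CH that is ortho to one benzyloxy group and para to the other, rather than the CH activated only by the methoxy group.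

Step 8
Reactants: 13 4-[2,6-bis(benzyloxy)-3-bromo-5-methoxyphenyl]-2-methylbutan-2-ol
Product: 15 2,4-bis(benzyloxy)-3-(3-hydroxy-3-methylbutyl)-5-methoxybenzaldehyde, via dilithio species 14 (not isolated)
Conditions: n-BuLi (2.2 eq), THF, −78 °C; DMF, −78 → 0 °C; aq NH4Cl
Reagents that add atoms: N,N-dimethylformamide, CN(C)C=O
Why: The first equivalent of base makes the alkoxide, the second performs Br/Li exchange, and the aryllithium is formylated by DMF (Bouveault-type formylation).

Step 9
Reactants: 16 2',4',6'-trihydroxyacetophenone (phloroacetophenone)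
Product: 17 1-[2,4-bis(benzyloxy)-6-hydroxyphenyl]ethan-1-one
Conditions: BnBr (2.1 eq), K2CO3, DMF, rt
Reagents that add atoms: benzyl bromide, BrCc1ccccc1
Why: Williamson etherification stops at the dibenzyl ether because the remaining ortho OH is hydrogen-bonded to the ketone and much less nucleophilic.

Step 10
Reactants: 15 2,4-bis(benzyloxy)-3-(3-hydroxy-3-methylbutyl)-5-methoxybenzaldehyde; 17 1-[2,4-bis(benzyloxy)-6-hydroxyphenyl]ethan-1-one
Product: 19 (E)-1-[2,4-bis(benzyloxy)-6-hydroxyphenyl]-3-[2,4-bis(benzyloxy)-3-(3-hydroxy-3-methylbutyl)-5-methoxyphenyl]prop-2-en-1-one, via aldol adduct 18 (not isolated)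
Conditions: KOH (50% aq), EtOH/THF, rt, 48 h; AcOH to pH 6
Reagents that add atoms: none
Why: Claisen–Schmidt crossed aldol condensation of the methyl ketone enolate with a non-enolisable aldehyde, with E1cB dehydration giving the conjugated (E)-chalcone.

Step 11
Reactants: 19 the (E)-chalcone
Product: 20 rac-1-[2,4-bis(benzyloxy)-6-hydroxyphenyl]-2-[2,4-bis(benzyloxy)-3-(3-hydroxy-3-methylbutyl)-5-methoxyphenyl]-3,3-dimethoxypropan-1-one
Conditions: Tl(NO3)3·3H2O (1.1 eq), MeOH/CH2Cl2, rt
Reagents that add atoms: methanol, CO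
Why: Thallium(III)-mediated oxidative rearrangement (oxythallation, then 1,2-aryl shift of the strongly donating 2,4-dialkoxyaryl group) gives the acetal; its racemic stereocentre is destroyed in the next step.

Step 12
Reactants: 20 the dimethyl acetal
Product: 22 5,7-bis(benzyloxy)-3-[2,4-bis(benzyloxy)-3-(3-hydroxy-3-methylbutyl)-5-methoxyphenyl]-4H-chromen-4-one, via 2-methoxyisoflavanone 21 (not isolated)
Conditions: 2 M aq HCl, THF (1:4), 50 °C
Reagents that add atoms: none
Why: Acid-catalysed transacetalisation by the free 2'-OH followed by loss of methanol gives the γ-pyrone, while the aqueous medium protects the tertiary alcohol from methyl ether formation.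

Step 13
Reactants: 22 the tetra-O-benzyl isoflavone
Product: 23 5,7-dihydroxy-3-[2,4-dihydroxy-3-(3-hydroxy-3-methylbutyl)-5-methoxyphenyl]-4H-chromen-4-one (target)
Conditions: H2 (1 atm), 10% Pd/C, THF/MeOH, rt, stopped after uptake of 4 eq H2
Reagents that add atoms: none
Why: Catalytic hydrogenolysis removes all four benzyl ethers under neutral conditions, so the tertiary alcohol cannot cyclise onto the neighbouring phenols and the chromone C2=C3 bond is kept.

**Compound list**
1 | isovanillin (3-hydroxy-4-methoxybenzaldehyde) | COc1ccc(C=O)cc1O | starting material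
2 | 2-bromo-3-hydroxy-4-methoxybenzaldehyde | COc1ccc(C=O)c(Br)c1O | intermediate
3 | 3-(benzyloxy)-2-bromo-4-methoxybenzaldehyde | COc1ccc(C=O)c(Br)c1OCc1ccccc1 | intermediate
4 | 3-(benzyloxy)-2-bromo-4-methoxyphenyl formate (not isolated) | COc1ccc(OC=O)c(Br)c1OCc1ccccc1 | intermediate
5 | 3-(benzyloxy)-2-bromo-4-methoxyphenol | COc1ccc(O)c(Br)c1OCc1ccccc1 | intermediate
6 | 1,3-bis(benzyloxy)-2-bromo-4-methoxybenzene | COc1ccc(OCc2ccccc2)c(Br)c1OCc1ccccc1 | intermediate
7 | prenyl bromide (1-bromo-3-methylbut-2-ene) | CC(C)=CCBr | starting material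
8 | [2,6-bis(benzyloxy)-3-methoxyphenyl]lithium (not isolated) | COc1ccc(OCc2ccccc2)c([Li])c1OCc1ccccc1 | intermediate
9 | [2,6-bis(benzyloxy)-3-methoxyphenyl]copper(I) (not isolated) | COc1ccc(OCc2ccccc2)c([Cu])c1OCc1ccccc1 | intermediate
10 | 1,3-bis(benzyloxy)-4-methoxy-2-(3-methylbut-2-en-1-yl)benzene | COc1ccc(OCc2ccccc2)c(CC=C(C)C)c1OCc1ccccc1 | intermediate
11 | rac-{1-[2,6-bis(benzyloxy)-3-methoxyphenyl]-3-hydroxy-3-methylbutan-2-yl}mercury(II) acetate (not isolated) | COc1ccc(OCc2ccccc2)c(CC([Hg]OC(C)=O)C(C)(C)O)c1OCc1ccccc1 | intermediate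
12 | 4-[2,6-bis(benzyloxy)-3-methoxyphenyl]-2-methylbutan-2-ol | COc1ccc(OCc2ccccc2)c(CCC(C)(C)O)c1OCc1ccccc1 | intermediate
13 | 4-[2,6-bis(benzyloxy)-3-bromo-5-methoxyphenyl]-2-methylbutan-2-ol | COc1cc(Br)c(OCc2ccccc2)c(CCC(C)(C)O)c1OCc1ccccc1 | intermediate
14 | lithium 4-[2,6-bis(benzyloxy)-3-lithio-5-methoxyphenyl]-2-methylbutan-2-olate (not isolated) | COc1cc([Li])c(OCc2ccccc2)c(CCC(C)(C)O[Li])c1OCc1ccccc1 | intermediate
15 | 2,4-bis(benzyloxy)-3-(3-hydroxy-3-methylbutyl)-5-methoxybenzaldehyde | COc1cc(C=O)c(OCc2ccccc2)c(CCC(C)(C)O)c1OCc1ccccc1 | intermediate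
16 | 2',4',6'-trihydroxyacetophenone | CC(=O)c1c(O)cc(O)cc1O | starting material
17 | 1-[2,4-bis(benzyloxy)-6-hydroxyphenyl]ethan-1-one | CC(=O)c1c(O)cc(OCc2ccccc2)cc1OCc1ccccc1 | intermediate
18 | rac-1-[2,4-bis(benzyloxy)-6-hydroxyphenyl]-3-[2,4-bis(benzyloxy)-3-(3-hydroxy-3-methylbutyl)-5-methoxyphenyl]-3-hydroxypropan-1-one (not isolated) | COc1cc(C(O)CC(=O)c2c(O)cc(OCc3ccccc3)cc2OCc2ccccc2)c(OCc2ccccc2)c(CCC(C)(C)O)c1OCc1ccccc1 | intermediate
19 | (E)-1-[2,4-bis(benzyloxy)-6-hydroxyphenyl]-3-[2,4-bis(benzyloxy)-3-(3-hydroxy-3-methylbutyl)-5-methoxyphenyl]prop-2-en-1-one | COc1cc(/C=C/C(=O)c2c(O)cc(OCc3ccccc3)cc2OCc2ccccc2)c(OCc2ccccc2)c(CCC(C)(C)O)c1OCc1ccccc1 | intermediate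
20 | rac-1-[2,4-bis(benzyloxy)-6-hydroxyphenyl]-2-[2,4-bis(benzyloxy)-3-(3-hydroxy-3-methylbutyl)-5-methoxyphenyl]-3,3-dimethoxypropan-1-one | COc1cc(C(C(OC)OC)C(=O)c2c(O)cc(OCc3ccccc3)cc2OCc2ccccc2)c(OCc2ccccc2)c(CCC(C)(C)O)c1OCc1ccccc1 | intermediate
21 | 5,7-bis(benzyloxy)-3-[2,4-bis(benzyloxy)-3-(3-hydroxy-3-methylbutyl)-5-methoxyphenyl]-2-methoxychroman-4-one (racemic diastereomer mixture, not isolated) | COc1cc(C2C(OC)Oc3cc(OCc4ccccc4)cc(OCc4ccccc4)c3C2=O)c(OCc2ccccc2)c(CCC(C)(C)O)c1OCc1ccccc1 | intermediate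
22 | 5,7-bis(benzyloxy)-3-[2,4-bis(benzyloxy)-3-(3-hydroxy-3-methylbutyl)-5-methoxyphenyl]-4H-chromen-4-one | COc1cc(-c2coc3cc(OCc4ccccc4)cc(OCc4ccccc4)c3c2=O)c(OCc2ccccc2)c(CCC(C)(C)O)c1OCc1ccccc1 | intermediate
23 | 5,7-dihydroxy-3-[2,4-dihydroxy-3-(3-hydroxy-3-methylbutyl)-5-methoxyphenyl]-4H-chromen-4-one | COc1cc(-c2coc3cc(O)cc(O)c3c2=O)c(O)c(CCC(C)(C)O)c1O | target

**Totals**
Total step count: 13 (B-ring branch steps 1–8, A-ring branch step 9, convergent steps 10–13).
Longest linear sequence: 12 steps (1–8, then 10–13).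

**Three steps most likely to fail, with fallbacks**

Step 5 (aryllithium/copper prenylation). The 2,6-bis(benzyloxy)aryllithium can decompose by benzylic proton transfer if it warms, and the allylation can give some of the γ-coupled (reverse-prenyl) isomer. The fallback sets out from 6 and avoids organolithium chemistry. A Heck reaction of 6 with 2-methylbut-3-en-2-ol (Pd(OAc)2, P(t-Bu)3·HBF4, K2CO3, DMF, 110 °C) gives (E)-4-[2,6-bis(benzyloxy)-3-methoxyphenyl]-2-methylbut-3-en-2-ol F1, which already carries the tertiary alcohol. Diimide reduction of the styrenyl double bond (TsNHNH2, NaOAc, THF/H2O, reflux) leaves the benzyl ethers untouched and comes back to the route at 12, bypassing 10 and the mercury step.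

Step 8 (Br/Li exchange and formylation of a substrate with a free tertiary alcohol). Incomplete exchange or protonation of the dianion would return debrominated 12. The fallback sets out from 13. Suzuki–Miyaura vinylation with potassium vinyltrifluoroborate (PdCl2(dppf), Cs2CO3, THF/H2O, 80 °C) gives 4-[2,6-bis(benzyloxy)-3-ethenyl-5-methoxyphenyl]-2-methylbutan-2-ol F2. Lemieux–Johnson cleavage (cat. OsO4, NaIO4, 2,6-lutidine, dioxane/H2O) then comes back to the route at aldehyde 15.

Step 11 (thallium(III) oxidative rearrangement). Possible problems are aurone formation through the free 2'-OH, oxidation of the trioxygenated B ring, and methanolysis of the tertiary alcohol by the nitric acid released. The fallback sets out from chalcone 19. Ring closure with NaOAc in refluxing EtOH (intramolecular oxa-Michael addition) gives racemic 5,7-bis(benzyloxy)-2-[2,4-bis(benzyloxy)-3-(3-hydroxy-3-methylbutyl)-5-methoxyphenyl]chroman-4-one F3. Oxidative 2,3-aryl migration of this flavanone with [hydroxy(tosyloxy)iodo]benzene in MeCN comes back to the route at isoflavone 22, bypassing 20 and 21.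

**Further compounds**
F1 | step 5 | (E)-4-[2,6-bis(benzyloxy)-3-methoxyphenyl]-2-methylbut-3-en-2-ol | COc1ccc(OCc2ccccc2)c(/C=C/C(C)(C)O)c1OCc1ccccc1
F2 | step 8 | 4-[2,6-bis(benzyloxy)-3-ethenyl-5-methoxyphenyl]-2-methylbutan-2-ol | COc1cc(C=C)c(OCc2ccccc2)c(CCC(C)(C)O)c1OCc1ccccc1
F3 | step 11 | rac-5,7-bis(benzyloxy)-2-[2,4-bis(benzyloxy)-3-(3-hydroxy-3-methylbutyl)-5-methoxyphenyl]chroman-4-one | COc1cc(C2CC(=O)c3c(OCc4ccccc4)cc(OCc4ccccc4)cc3O2)c(OCc2ccccc2)c(CCC(C)(C)O)c1OCc1ccccc1
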